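**Assumption:** the SMILES is read as (2R,3S,3aS,5R), i.e. aryl, 3-Me, 3a-allyl and 5-OMe all on the same face; a one-flask addition/quench/dehydration is counted as one step.

## Retrosynthetic overview

1. Target ⇐ kinetic C5 protonation of the enolate formed by 6π-electrocyclisation of a trienolate (C3a–C4 bond; the carbocycle is formed last).
2. The trienolate comes from 2-(acylmethylene)oxolane 14, made from lactone 11 and the enolate of 3-methoxybut-3-en-2-one (C7a–C7 bond), then dehydration.
3. Lactone 11 (the O-ring, formed first) ⇐ Felkin addition of ArMgBr to aldehyde 8 (C2–Ar), lactonisation, loss of the extra carboxyl.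
4. Aldehyde 8 ⇐ SN2 inversion of ethyl L-lactate triflate by di-tert-butyl malonate (C3–C3a; C3 is the purchased stereocentre), then allylation and ester reduction.

## Route

**Step 1**
Reactants: 1 ethyl (S)-lactate; 2 triflic anhydride
Product: 3 ethyl (2S)-2-(triflyloxy)propanoate
Conditions: Tf2O, 2,6-lutidine, CH2Cl2, −78 → 0 °C
Reagents that add atoms: triflic anhydride, O=S(=O)(OS(=O)(=O)C(F)(F)F)C(F)(F)F
Why: O-sulfonylation does not touch the stereocentre and gives an α-triflyloxy ester that reacts by clean SN2.

**Step 2**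
Reactants: 3; 4 di-tert-butyl malonate
Product: 5 di-tert-butyl 2-[(2S)-1-ethoxy-1-oxopropan-2-yl]propanedioate
Conditions: NaH, THF, 0 °C → rt
Reagents that add atoms: di-tert-butyl malonate, CC(C)(C)OC(=O)CC(=O)OC(C)(C)C
Why: Malonate SN2 on the α-triflyloxy ester goes with inversion, so the lactate carbon becomes C3 with the target's configuration (the descriptor stays S only because CIP priorities change).

**Step 3**
Reactants: 5; 6 allyl bromide
Product: 7 di-tert-butyl 2-allyl-2-[(2S)-1-ethoxy-1-oxopropan-2-yl]propanedioate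
Conditions: NaH, THF/DMF, 0 °C → rt
Reagents that add atoms: allyl bromide, C=CCBr
Why: Malonate alkylation; only the malonate C–H (pKa ~13) is deprotonated, so the ester α-stereocentre is not epimerised.

**Step 4**
Reactants: 7
Product: 8 di-tert-butyl 2-allyl-2-[(2S)-1-oxopropan-2-yl]propanedioate
Conditions: DIBAL-H (1.1 equiv), CH2Cl2, −78 °C; Rochelle salt
Reagents that add atoms: none
Why: Partial reduction of the ethyl ester to the aldehyde; the two tert-butyl esters on the quaternary carbon are inert at −78 °C.

**Step 5**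
Reactants: 8; 9 (3,4,5-trimethoxyphenyl)magnesium bromide (commercial THF solution)
Product: 10 tert-butyl (4S,5R)-3-allyl-4-methyl-2-oxo-5-(3,4,5-trimethoxyphenyl)oxolane-3-carboxylate (4,5-cis; C3 either)
Conditions: THF, −78 °C → rt (anhydrous CeCl3 optional)
Reagents that add atoms: ArMgBr, COc1cc([Mg]Br)cc(OC)c1OC
Why: Felkin–Anh addition anti to the bulky quaternary malonate carbon gives the 1,2-syn alcohol (new C2 = R), and its alkoxide lactonises onto one tert-butyl ester to give the 4,5-cis lactone.

**Step 6**
Reactants: 10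
Product: 11 (4S,5R)-3-allyl-4-methyl-5-(3,4,5-trimethoxyphenyl)oxolan-2-one (C3 epimer mixture, irrelevant)
Conditions: TFA/CH2Cl2 (1:4), 0 °C → rt; concentrate; toluene, 110 °C
Reagents that add atoms: none
Why: tert-Butyl ester cleavage and decarboxylation of the α-carboxy lactone; C3a is planarised later, so its configuration does not matter.

**Step 7**
Reactants: 12 3,3-dimethoxybutan-2-one
Product: 13 3-methoxybut-3-en-2-one
Conditions: TsOH (cat.), 140 °C, distil off MeOH
Reagents that add atoms: none
Why: Acid-catalysed ketal-to-enol-ether elimination.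

**Step 8**
Reactants: 11; 13
Product: 14 1-[(4S,5R)-3-allyl-4-methyl-5-(3,4,5-trimethoxyphenyl)oxolan-2-ylidene]-3-methoxybut-3-en-2-one
Conditions: 13, LDA, THF, −78 °C; add 11, −78 → −40 °C; NH4Cl; then PPTS (cat.), CH2Cl2, 4 Å MS, rt
Reagents that add atoms: 3-methoxybut-3-en-2-one, CC(=O)C(=C)OC
Why: Claisen-type addition of the kinetic methyl-ketone enolate to the lactone carbonyl gives a lactol that dehydrates to the conjugated 2-alkylidene oxolane; the lactone α-H is less acidic than the ketone, so C2 and C3 are untouched.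

**Step 9**
Reactants: 14
Product: 15 target
Conditions: KHMDS (1.1 equiv), THF (0.01 M), −78 → 0 °C; re-cool to −78 °C; quench with 2,6-di-tert-butyl-4-methylphenol (or AcOH)
Reagents that add atoms: none
Why: Deprotonation at C3a (the only acidic C–H) gives a cross-conjugated trienolate that undergoes oxyanion-accelerated disrotatory 6π-electrocyclisation (equivalently a 6-endo vinylogous Michael). C4 bonds anti to the C3-methyl and C2-aryl, which puts the allyl cis to them (3aS); kinetic protonation of the C5 enolate anti to the pseudo-axial allyl gives 5-OMe cis to allyl (5R).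

## Compound list

1 | ethyl (S)-lactate | C[C@H](O)C(=O)OCC | starting material
2 | trifluoromethanesulfonic anhydride | O=S(=O)(OS(=O)(=O)C(F)(F)F)C(F)(F)F | starting material (reagent)
3 | ethyl (2S)-2-{[(trifluoromethyl)sulfonyl]oxy}propanoate | C[C@H](OS(=O)(=O)C(F)(F)F)C(=O)OCC | intermediate
4 | di-tert-butyl malonate | CC(C)(C)OC(=O)CC(=O)OC(C)(C)C | starting material
5 | di-tert-butyl 2-[(2S)-1-ethoxy-1-oxopropan-2-yl]propanedioate | C[C@@H](C(C(=O)OC(C)(C)C)C(=O)OC(C)(C)C)C(=O)OCC | intermediate
6 | allyl bromide | C=CCBr | starting material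
7 | di-tert-butyl 2-allyl-2-[(2S)-1-ethoxy-1-oxopropan-2-yl]propanedioate | C[C@@H](C(CC=C)(C(=O)OC(C)(C)C)C(=O)OC(C)(C)C)C(=O)OCC | intermediate
8 | di-tert-butyl 2-allyl-2-[(2S)-1-oxopropan-2-yl]propanedioate | C[C@@H](C(CC=C)(C(=O)OC(C)(C)C)C(=O)OC(C)(C)C)C=O | intermediate
9 | (3,4,5-trimethoxyphenyl)magnesium bromide | COc1cc([Mg]Br)cc(OC)c1OC | starting material
10 | tert-butyl (4S,5R)-3-allyl-4-methyl-2-oxo-5-(3,4,5-trimethoxyphenyl)oxolane-3-carboxylate | C=CCC1(C(=O)OC(C)(C)C)[C@H](C)[C@H](c2cc(OC)c(OC)c(OC)c2)OC1=O | intermediate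
11 | (4S,5R)-3-allyl-4-methyl-5-(3,4,5-trimethoxyphenyl)oxolan-2-one | C=CCC1[C@H](C)[C@H](c2cc(OC)c(OC)c(OC)c2)OC1=O | intermediate
12 | 3,3-dimethoxybutan-2-one | CC(=O)C(C)(OC)OC | starting material
13 | 3-methoxybut-3-en-2-one | CC(=O)C(=C)OC | intermediate
14 | 1-[(4S,5R)-3-allyl-4-methyl-5-(3,4,5-trimethoxyphenyl)oxolan-2-ylidene]-3-methoxybut-3-en-2-one | C=CCC1[C@H](C)[C@H](c2cc(OC)c(OC)c(OC)c2)OC1=CC(=O)C(=C)OC | intermediate
15 | (2R,3S,3aS,5R)-3a-allyl-5-methoxy-3-methyl-2-(3,4,5-trimethoxyphenyl)-3,3a,4,5-tetrahydrobenzofuran-6(2H)-one | C=CC[C@@]12C[C@@H](OC)C(=O)C=C1O[C@@H](c1cc(OC)c(OC)c(OC)c1)[C@H]2C | target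

## Step count and risks

**Total steps:** 9. **Longest linear sequence:** 8 (steps 1–6, 8, 9).

**Steps most likely to fail, with fallbacks**

1. **Step 9** (electrocyclisation and C5 protonation; the cis-5-OMe product is probably the less stable epimer, so selectivity and epimerisation on work-up are the concern). Fallback: reverse the bond order on the lactone. Add the lithium enolate of 11 to methyl vinyl ketone (C3a–C4 formed anti to the methyl), close the ring by intramolecular Claisen condensation and dehydration, then install C5 by α′-hydroxylation (trans to allyl), triflation and SN2 displacement with methanol (inversion to cis).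
2. **Step 8** (ketone enolate addition to a hindered lactone; the dienone product is sensitive). Fallback: open 11 with MeLi to the methyl-ketone lactol and C-acylate its kinetic dianion with the Weinreb amide of 2-methoxyacrylic acid, then cyclodehydrate to 14.
3. **Step 5** (Felkin diastereoselectivity at C2). Fallback: set C2 and C3 together by a [2,3]-Wittig rearrangement of the 3,4,5-trimethoxybenzyl ether of (S,Z)-pent-3-en-2-ol (also from ethyl L-lactate; syn-selective with chirality transfer). Then Wacker oxidation and haloform cleavage give the cis lactone, and LDA/allyl bromide gives 11.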